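## Retrosynthetic overview

1. 2-O-Acetylzeylenone ⇐ its 4,5-dihydro ketol by α,β-dehydrogenation of the ketone; the enone is made last.
2. Dihydro ketol ⇐ open-chain 6-oxoheptanal by forming C1–C6 with a carbene catalyst: the aldehyde carbon reacts as an acyl anion (Breslow intermediate) with the ketone carbon. This closes the only ring that is built, the carbocycle, and sets the C1 carbinol.
3. Keto-aldehyde ⇐ hex-5-en-2-ulose triester by linear hydroformylation; CO supplies C6.
4. Enulose ⇐ 6-iodo-2,3-O-isopropylidene-L-sorbofuranose dibenzoate by zinc ring fragmentation, which opens the furanose and dioxolane rings and frees one hydroxyl for the acetate.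
5. Iodide ⇐ diacetone-L-sorbose; sorbose C3/C4 become target C2/C3, and every ester put on is one the target keeps.

Assumption: 2,3:4,6-di-O-isopropylidene-α-L-sorbofuranose is bought, and the route is written for the catalyst antipode in step 7 that a two-vial test shows to be matched to the substrate.

Target numbering used below: C1 = C(OH)CH2OBz, C2 = CH–OAc, C3 = CH–OBz, C4=C5, C6 = C=O.

## Route

Step 1
Reactants: 1 2,3:4,6-di-O-isopropylidene-α-L-sorbofuranose
Product: 2 2,3-O-isopropylidene-α-L-sorbofuranose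
Conditions: AcOH/H2O (3:2), 40 °C
Reagents that add atoms: none
Why: Selective acetal hydrolysis, in which the six-membered 4,6-dioxane acetal is much more acid-labile than the cis-fused 2,3-dioxolane at the anomeric carbon, so cleavage stops at the monoacetonide without touching a stereocentre.

Step 2
Reactants: 2 2,3-O-isopropylidene-α-L-sorbofuranose
Product: 3 6-deoxy-6-iodo-2,3-O-isopropylidene-α-L-sorbofuranose
Conditions: PPh3 (1.2 eq), I2 (1.2 eq), imidazole (2.5 eq), THF, 0 °C → rt
Reagents that add atoms: iodine, II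
Why: Appel-type (Garegg–Samuelsson) iodination is an SN2 displacement and so selects the unhindered primary C6–OH over the neopentyl-like C1–OH next to the ketal carbon and over the secondary C4–OH.

Step 3
Reactants: 3 6-deoxy-6-iodo-2,3-O-isopropylidene-α-L-sorbofuranose
Product: 4 1,4-di-O-benzoyl-6-deoxy-6-iodo-2,3-O-isopropylidene-α-L-sorbofuranose
Conditions: BzCl (2.5 eq), pyridine, DMAP (cat.), CH2Cl2, 0 °C → rt
Reagents that add atoms: benzoyl chloride, O=C(Cl)c1ccccc1
Why: DMAP-catalysed acylation esterifies both remaining hydroxyls and so installs the two benzoates of the target (sorbose O1 = CH2OBz, sorbose O4 = C3–OBz).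

Step 4
Reactants: 4 1,4-di-O-benzoyl-6-deoxy-6-iodo-2,3-O-isopropylidene-α-L-sorbofuranose
Product: 6 (3S,4R)-1,4-bis(benzoyloxy)-3-hydroxyhex-5-en-2-one, via ring-opened hemiketal 5 (not isolated)
Conditions: activated Zn dust (10 eq), THF/H2O (4:1), sonication, 40 °C; crude product taken on directly
Reagents that add atoms: none
Why: Bernet–Vasella reductive fragmentation, in which zinc inserts into the C6–I bond and expels the β ring oxygen to give the C5=C6 alkene and a C2 hemiketal that collapses to the ketone with loss of acetone, freeing O3 alone while C3 and C4 (target C2 and C3) are untouched.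

Step 5
Reactants: 6 (3S,4R)-1,4-bis(benzoyloxy)-3-hydroxyhex-5-en-2-one
Product: 7 (3S,4R)-3-acetoxy-1,4-bis(benzoyloxy)hex-5-en-2-one
Conditions: Ac2O, pyridine, CH2Cl2, 0 °C
Reagents that add atoms: acetic anhydride, CC(=O)OC(C)=O
Why: Acetylation of the only free hydroxyl places the target's acetate, with pyridine at 0 °C being too weak a base to epimerise C3 or to eliminate the β-benzoate.

Step 6
Reactants: 7 (3S,4R)-3-acetoxy-1,4-bis(benzoyloxy)hex-5-en-2-one
Product: 8 (4R,5S)-5-acetoxy-4,7-bis(benzoyloxy)-6-oxoheptanal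
Conditions: Rh(acac)(CO)2 (1 mol %), BiPhePhos (2 mol %), CO/H2 (1:1, 10 bar), toluene, 60 °C
Reagents that add atoms: carbon monoxide, [C-]#[O+]
Why: Rhodium/bisphosphite hydroformylation of a monosubstituted alkene next to a branched allylic carbon is strongly linear-selective and adds the seventh skeletal carbon (target C6) as an aldehyde under neutral conditions that leave the esters and the ketone alone.

Step 7
Reactants: 8 (4R,5S)-5-acetoxy-4,7-bis(benzoyloxy)-6-oxoheptanal
Product: 9 [(1S,2S,3R)-2-acetoxy-3-(benzoyloxy)-1-hydroxy-6-oxocyclohexyl]methyl benzoate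
Conditions: aminoindanol-derived N-C6F5 triazolium tetrafluoroborate (Rovis type, matched antipode, 10 mol %), i-Pr2NEt (10 mol %), toluene (0.05 M), 0 °C → rt
Reagents that add atoms: none
Why: Intramolecular NHC-catalysed crossed aldehyde–ketone benzoin reaction, in which the aldehyde becomes its Breslow (acyl-anion) intermediate and adds to the doubly α-oxygenated ketone through a chair-like, Felkin–Anh-type transition state (forming bond anti to the C–OAc bond; CH2OBz, OAc and OBz equatorial; carbonyl oxygen axial), so that attack on the Re face (O > CH(OAc) > CH2OBz), reinforced by the chiral carbene, gives the S carbinol with OH cis to OAc, while the catalytic weak base keeps E1cB loss of the β-benzoate slow.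

Step 8
Reactants: 9 [(1S,2S,3R)-2-acetoxy-3-(benzoyloxy)-1-hydroxy-6-oxocyclohexyl]methyl benzoate
Product: 10 2-O-acetylzeylenone, [(1S,2S,3R)-2-acetoxy-3-(benzoyloxy)-1-hydroxy-6-oxocyclohex-4-en-1-yl]methyl benzoate
Conditions: IBX (2.5 eq), 4-methoxypyridine N-oxide (2.5 eq), DMSO, rt
Reagents that add atoms: none
Why: IBX dehydrogenation of a ketone (Nicolaou) proceeds through the only possible enol, toward C5 because C1 is quaternary, and gives the C4=C5 enone at room temperature without base, so the three stereocentres and the esters are not disturbed.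

## Compound list

1 | 2,3:4,6-di-O-isopropylidene-α-L-sorbofuranose | OC[C@]12OC(C)(C)O[C@H]1[C@@H]1OC(C)(C)OC[C@@H]1O2 | starting material
2 | 2,3-O-isopropylidene-α-L-sorbofuranose | OC[C@]12OC(C)(C)O[C@H]1[C@H](O)[C@H](CO)O2 | intermediate
3 | 6-deoxy-6-iodo-2,3-O-isopropylidene-α-L-sorbofuranose | OC[C@]12OC(C)(C)O[C@H]1[C@H](O)[C@H](CI)O2 | intermediate
4 | 1,4-di-O-benzoyl-6-deoxy-6-iodo-2,3-O-isopropylidene-α-L-sorbofuranose | O=C(OC[C@]12OC(C)(C)O[C@H]1[C@H](OC(=O)c1ccccc1)[C@H](CI)O2)c1ccccc1 | intermediate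
5 | ring-opened hemiketal, [(4S,5S)-5-[(1R)-1-(benzoyloxy)prop-2-en-1-yl]-4-hydroxy-2,2-dimethyl-1,3-dioxolan-4-yl]methyl benzoate | O=C(OC[C@]1(O)OC(C)(C)O[C@H]1[C@H](OC(=O)c1ccccc1)C=C)c1ccccc1 | intermediate
6 | (3S,4R)-1,4-bis(benzoyloxy)-3-hydroxyhex-5-en-2-one | O[C@H](C(=O)COC(=O)c1ccccc1)[C@H](OC(=O)c1ccccc1)C=C | intermediate
7 | (3S,4R)-3-acetoxy-1,4-bis(benzoyloxy)hex-5-en-2-one | CC(=O)O[C@H](C(=O)COC(=O)c1ccccc1)[C@H](OC(=O)c1ccccc1)C=C | intermediate
8 | (4R,5S)-5-acetoxy-4,7-bis(benzoyloxy)-6-oxoheptanal | CC(=O)O[C@H](C(=O)COC(=O)c1ccccc1)[C@H](OC(=O)c1ccccc1)CCC=O | intermediate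
9 | [(1S,2S,3R)-2-acetoxy-3-(benzoyloxy)-1-hydroxy-6-oxocyclohexyl]methyl benzoate (4,5-dihydro-2-O-acetylzeylenone) | CC(=O)O[C@H]1[C@H](OC(=O)c2ccccc2)CCC(=O)[C@]1(O)COC(=O)c1ccccc1 | intermediate
10 | 2-O-acetylzeylenone, [(1S,2S,3R)-2-acetoxy-3-(benzoyloxy)-1-hydroxy-6-oxocyclohex-4-en-1-yl]methyl benzoate | CC(=O)O[C@H]1[C@H](OC(=O)c2ccccc2)C=CC(=O)[C@]1(O)COC(=O)c1ccccc1 | target

## Step count and risks

Total step count: 8. Longest linear sequence: 8 (fully linear, from 1).

The three steps most likely to fail are steps 7, 8 and 4.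

**Step 7 (carbene-catalysed ring closure).** Keto-aldehyde 8 carries an acidic C–H between the ketone and the acetate with a benzoate in the β position, so base can cause elimination or epimerisation before cyclisation. The C1 configuration also depends on the chair transition state and the catalyst antipode behaving as argued. The fallback sets out from 7 and comes back at 10, bypassing steps 6 to 8. 1-Methoxyallene is lithiated (n-BuLi, THF, −78 °C), transmetallated with anhydrous CeCl3 to a weakly basic acryloyl-anion equivalent, and added to ketone 7 at −78 °C. Addition anti to the C–OAc bond (polar Felkin–Anh) gives the same C1 configuration in (4S,5S,6R)-5-acetoxy-6-(benzoyloxy)-4-[(benzoyloxy)methyl]-4-hydroxy-3-methoxyocta-1,2,7-triene F3. Cold dilute H2SO4 in THF hydrolyses the allenyl ether to the vinyl ketone (4S,5S,6R)-5-acetoxy-6-(benzoyloxy)-4-[(benzoyloxy)methyl]-4-hydroxyocta-1,7-dien-3-one F4. Ring-closing metathesis (Hoveyda–Grubbs II, toluene, 60 °C) then gives 10.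

**Step 8 (dehydrogenation).** IBX may react sluggishly with this electron-poor ketone, or the tertiary α-ketol may be degraded. The fallback sets out from 9 and comes back at 10. PhSeCl in EtOAc at rt selenenylates through the enol under acid catalysis, without base, to give [(1S,2S,3R)-2-acetoxy-3-(benzoyloxy)-1-hydroxy-6-oxo-5-(phenylselanyl)cyclohexyl]methyl benzoate F5 as a mixture of C5 epimers. Oxidation with H2O2/pyridine in CH2Cl2 at 0 °C and syn-elimination of the selenoxide, which can only go toward C4, gives 10.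

**Step 4 (zinc fragmentation).** The zinc alkoxide at O3 sits next to the O4 benzoate and can cause benzoyl migration. The free α-ketol 6 is fragile, and zinc may reductively cleave the new α-benzoyloxy ketone. The fallback sets out from 4 and comes back at 7. HCl in MeOH (from AcCl, 0 °C → rt) exchanges the acetonide for a methyl ketoside and gives methyl 1,4-di-O-benzoyl-6-deoxy-6-iodo-L-sorbofuranoside F1 (α/β mixture, free 3-OH). Ac2O/pyridine gives methyl 3-O-acetyl-1,4-di-O-benzoyl-6-deoxy-6-iodo-L-sorbofuranoside F2. Zinc fragmentation of F2 expels methanol from the anomeric carbon and delivers acetate 7 directly, so neither an O3 alkoxide nor the free ketol 6 is ever formed.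

## Further compounds

F1 | step 4 | methyl 1,4-di-O-benzoyl-6-deoxy-6-iodo-L-sorbofuranoside (α/β mixture at C2) | COC1(COC(=O)c2ccccc2)O[C@@H](CI)[C@@H](OC(=O)c2ccccc2)[C@@H]1O
F2 | step 4 | methyl 3-O-acetyl-1,4-di-O-benzoyl-6-deoxy-6-iodo-L-sorbofuranoside (α/β mixture at C2) | COC1(COC(=O)c2ccccc2)O[C@@H](CI)[C@@H](OC(=O)c2ccccc2)[C@@H]1OC(C)=O
F3 | step 7 | (4S,5S,6R)-5-acetoxy-6-(benzoyloxy)-4-[(benzoyloxy)methyl]-4-hydroxy-3-methoxyocta-1,2,7-triene | CC(=O)O[C@H]([C@@](O)(COC(=O)c1ccccc1)C(OC)=C=C)[C@H](OC(=O)c1ccccc1)C=C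
F4 | step 7 | (4S,5S,6R)-5-acetoxy-6-(benzoyloxy)-4-[(benzoyloxy)methyl]-4-hydroxyocta-1,7-dien-3-one | CC(=O)O[C@H]([C@@](O)(COC(=O)c1ccccc1)C(=O)C=C)[C@H](OC(=O)c1ccccc1)C=C
F5 | step 8 | [(1S,2S,3R)-2-acetoxy-3-(benzoyloxy)-1-hydroxy-6-oxo-5-(phenylselanyl)cyclohexyl]methyl benzoate (C5 epimers) | CC(=O)O[C@H]1[C@H](OC(=O)c2ccccc2)CC([Se]c2ccccc2)C(=O)[C@]1(O)COC(=O)c1ccccc1
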